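**Plan**

- Feature: in the oxolane (O1, C2 aryl, C3 bearing C9H2OH, C4 bearing the C7' aroyl, C5) the cis carbons C9 and C7' sit on adjacent ring carbons, so they can be the two carbons of one aryl alkyne held as a cyclobutene fused at C3–C4.
- Cuts: C9–OH and C7'=O go back to a C7'=C9 cyclobutene double bond; then C3–C9 and C4–C7' are cut together ([2+2] of an aryl chloroalkyne with a 2-aryl-2,5-dihydrofuran); then C2–aryl (Heck) and the alkyne carbon C9 (aldehyde homologation). Both aryl groups come from syringaldehyde.
- Forward: 2,3-dihydrofuran supplies the five-membered ring and is arylated; the cyclobutene is fused on in the key step and cut open again by dihydroxylation and glycol cleavage, leaving the monocyclic oxolane; aldehyde reduction and debenzylation finish.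
- Stereochemistry: C2 (S) comes from the ligand-controlled asymmetric Heck arylation; C3 and C4 come from the suprafacial cycloaddition on the face anti to the C2 aryl (2,3-trans, 3,4-cis); the ketone is unmasked by C=C cleavage, not through an enolate, so the cis C3/C4 pair is kept.

Key step: step 7

Abbreviations: Ar = 4-benzyloxy-3,5-dimethoxyphenyl. The oxolane locants above (C2–C5, C9, C7') are used in the explanations; in the bicyclic names C1 = C3, C5 = C4, C6 = C7', C7 = C9. tBuXPhos = 2-di-tert-butylphosphino-2',4',6'-triisopropylbiphenyl; BArF4 = tetrakis[3,5-bis(trifluoromethyl)phenyl]borate.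

Assumption: by correlation with the arylation of 2,3-dihydrofuran by phenyl triflate, (R)-tBu-PHOX is taken as the ligand enantiomer that gives the (S)-dihydrofuran; if the sense is the opposite, the antipodal ligand is used.

**Route**

Step 1
Reactants: 1 syringaldehyde
Product: 2 4-benzyloxy-3,5-dimethoxybenzaldehyde
Conditions: BnBr, K2CO3, DMF, 60 °C
Reagents that add atoms: benzyl bromide, BrCc1ccccc1
Why: Williamson etherification, in which the phenoxide of 1, although flanked by two methoxy groups, is alkylated by the unhindered benzylic bromide to give an ether that survives every step up to the final hydrogenolysis.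

Step 2
Reactants: 2 4-benzyloxy-3,5-dimethoxybenzaldehyde
Product: 4 4-benzyloxy-3,5-dimethoxyphenol, via aryl formate 3 (not isolated)
Conditions: mCPBA, CH2Cl2, rt; then MeOH, Et3N (cat.), rt
Reagents that add atoms: meta-chloroperbenzoic acid, OOC(=O)c1cccc(Cl)c1
Why: Baeyer–Villiger (Dakin-type) oxidation, in which the electron-rich trialkoxyaryl group migrates in preference to hydrogen in the Criegee intermediate to give the aryl formate, which is then methanolysed under mild base catalysis to the phenol.

Step 3
Reactants: 4 4-benzyloxy-3,5-dimethoxyphenol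
Product: 5 4-benzyloxy-3,5-dimethoxyphenyl trifluoromethanesulfonate
Conditions: Tf2O, pyridine, CH2Cl2, 0 °C
Reagents that add atoms: triflic anhydride, O=S(=O)(OS(=O)(=O)C(F)(F)F)C(F)(F)F
Why: O-sulfonylation of the only nucleophilic site of 4 gives the aryl triflate needed for the cationic Heck pathway.

Step 4
Reactants: 5 4-benzyloxy-3,5-dimethoxyphenyl trifluoromethanesulfonate; 6 2,3-dihydrofuran
Product: 7 (S)-2-(4-benzyloxy-3,5-dimethoxyphenyl)-2,5-dihydrofuran
Conditions: Pd2(dba)3 (3 mol %), (R)-tBu-PHOX (6 mol %), i-Pr2NEt, 6 (4 equiv), THF, 70 °C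
Reagents that add atoms: none
Why: Asymmetric intermolecular Mizoroki–Heck arylation, in which the triflate adds oxidatively to zerovalent palladium, the cationic arylpalladium–PHOX complex inserts one enantioface of the enol ether with the aryl group going to C2 (ligand control sets the C2 stereocentre), and the P,N-ligand complex releases the alkene after β-hydride elimination without re-insertion, so the 2,5-dihydro isomer is obtained.

Step 5
Reactants: 2 4-benzyloxy-3,5-dimethoxybenzaldehyde
Product: 8 4-benzyloxy-3,5-dimethoxyphenylacetylene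
Conditions: dimethyl (1-diazo-2-oxopropyl)phosphonate, K2CO3, MeOH, rt
Reagents that add atoms: Ohira–Bestmann reagent, COP(=O)(OC)C(=[N+]=[N-])C(C)=O
Why: Seyferth–Gilbert homologation in the Ohira–Bestmann variant, in which methanolysis of the reagent frees the diazomethylphosphonate anion, which olefinates the non-enolisable aldehyde to a diazoalkene that loses N2 and rearranges by 1,2-hydride shift to the terminal alkyne under conditions the benzyl ether tolerates.

Step 6
Reactants: 8 4-benzyloxy-3,5-dimethoxyphenylacetylene
Product: 9 1-chloro-2-(4-benzyloxy-3,5-dimethoxyphenyl)acetylene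
Conditions: CCl4, K2CO3, TBAF (10 mol %), THF, rt
Reagents that add atoms: carbon tetrachloride, ClC(Cl)(Cl)Cl
Why: Base-mediated 1-chlorination of a terminal alkyne, in which the acetylide abstracts chlorine from CCl4 by halophilic attack and the trichloromethyl anion so formed deprotonates the next alkyne, the chlorine serving as the activating group for step 7.

Step 7
Reactants: 7 (S)-2-(4-benzyloxy-3,5-dimethoxyphenyl)-2,5-dihydrofuran; 9 1-chloro-2-(4-benzyloxy-3,5-dimethoxyphenyl)acetylene
Product: 10 (1S,2S,5S)-7-chloro-2,6-bis(4-benzyloxy-3,5-dimethoxyphenyl)-3-oxabicyclo[3.2.0]hept-6-ene (cis-fused, cyclobutene on the face anti to the C2 aryl)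
Conditions: [(tBuXPhos)Au(NCMe)]BArF4 (5 mol %), CH2Cl2, 23 °C, slow addition of 9 to 7 (1.5 equiv)
Reagents that add atoms: none
Why: Proposed new method: the cationic monovalent gold centre binds the chloroalkyne as a π-complex, alkene carbon C4 attacks the aryl-bearing carbon C7' to give a cyclopropyl gold carbene (homoallyl cation) whose gold-bound carbon C9 then bonds to C3, and loss of the gold cation leaves the cyclobutene; the closest known reaction type is the gold-catalysed intermolecular [2+2] cycloaddition of aryl chloroalkynes with unactivated mono- and 1,2-disubstituted alkenes, extended here to a cyclic bis-allylic ether bearing a stereocentre. The four-membered ring closes by this stepwise, formally [2+2] addition, which is suprafacial on the alkene, so the new C3–C9 and C4–C7' bonds are cis and the ring fusion is cis. Both new stereocentres (C3 and C4) are controlled by the C2 stereocentre, because the bulky gold–alkyne complex approaches the nearly flat dihydrofuran on the face opposite to the C2 aryl group, which gives the 2,3-trans relationship. The step needs regioselectivity (C7' to C4, C9 to C3), and the substrate provides a modest bias for it: C4 is the alkene carbon remote from the substituted C2 and so is the one that attacks the hindered aryl-bearing alkyne carbon, while the charge building at C3 is flanked by the antiperiplanar C2–aryl bond. The chlorine makes the alkyne complex electrophilic enough for an inductively deactivated alkene and rules out gold acetylide formation, and the silver-free, acid-free catalyst spares the acid-labile benzylic allylic ether of 7.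

Step 8
Reactants: 10 (1S,2S,5S)-7-chloro-2,6-bis(4-benzyloxy-3,5-dimethoxyphenyl)-3-oxabicyclo[3.2.0]hept-6-ene
Product: 11 (1S,2S,5S)-2,6-bis(4-benzyloxy-3,5-dimethoxyphenyl)-3-oxabicyclo[3.2.0]hept-6-ene
Conditions: Pd(OAc)2 (5 mol %), XPhos (10 mol %), HCO2Na, DMF, 80 °C
Reagents that add atoms: none
Why: Palladium-catalysed formate hydrodehalogenation, in which the electron-rich biarylphosphine lets zerovalent palladium insert into the alkenyl C–Cl bond, formate replaces chloride and loses CO2 to give the palladium hydride, and reductive elimination forms the C9–H bond with the double bond kept in its aryl-conjugated position and the benzyl ethers and stereocentres untouched.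

Step 9
Reactants: 11 (1S,2S,5S)-2,6-bis(4-benzyloxy-3,5-dimethoxyphenyl)-3-oxabicyclo[3.2.0]hept-6-ene
Product: 12 (1R,2S,5R,6S,7S)-2,6-bis(4-benzyloxy-3,5-dimethoxyphenyl)-3-oxabicyclo[3.2.0]heptane-6,7-diol (cis diol, both hydroxyls on the convex face)
Conditions: OsO4 (2 mol %), NMO, acetone/H2O, rt
Reagents that add atoms: N-methylmorpholine N-oxide, C[N+]1([O-])CCOCC1; water, O
Why: Upjohn dihydroxylation of the only alkene present, a strained electron-rich styrene-type double bond, expected to occur from the convex face of the bicycle (syn to the bridgehead hydrogens), the two new carbinol centres being of no consequence because both are destroyed in step 10.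

Step 10
Reactants: 12 (1R,2S,5R,6S,7S)-2,6-bis(4-benzyloxy-3,5-dimethoxyphenyl)-3-oxabicyclo[3.2.0]heptane-6,7-diol
Product: 14 [(2S,3R,4R)-2-(4-benzyloxy-3,5-dimethoxyphenyl)-3-(hydroxymethyl)oxolan-4-yl](4-benzyloxy-3,5-dimethoxyphenyl)methanone, via keto aldehyde 13 (not isolated)
Conditions: NaIO4, THF/pH 7 buffer, 0 °C; extractive work-up; then NaBH(OAc)3, benzene, rt
Reagents that add atoms: none
Why: Malaprade glycol cleavage followed by chemoselective hydride reduction, in which periodate cleaves the cis diol through its cyclic ester under neutral conditions to unmask the C7' aryl ketone and the C9 aldehyde without enolisation, and NaBH(OAc)3, too weak a hydride donor for an electron-rich aryl ketone, reduces only the aldehyde, so C3 and C4 keep the cis relationship set in step 7.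

Step 11
Reactants: 14 [(2S,3R,4R)-2-(4-benzyloxy-3,5-dimethoxyphenyl)-3-(hydroxymethyl)oxolan-4-yl](4-benzyloxy-3,5-dimethoxyphenyl)methanone
Product: 15 ciwujiatone, [(2S,3R,4R)-2-(4-hydroxy-3,5-dimethoxyphenyl)-3-(hydroxymethyl)oxolan-4-yl](4-hydroxy-3,5-dimethoxyphenyl)methanone
Conditions: H2 (1 atm), Pd on carbon (10 wt %), EtOAc, rt, stopped at two equivalents of H2
Reagents that add atoms: none
Why: Catalytic hydrogenolysis under neutral conditions, in which the two phenolic benzyl ethers are cleaved much faster than the electron-rich aryl ketone or the C2–O benzylic ether is reduced, so the base-sensitive C4 centre and the rest of the molecule should stay intact.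

**Compound list**

1 | syringaldehyde (4-hydroxy-3,5-dimethoxybenzaldehyde) | COc1cc(C=O)cc(OC)c1O | starting material
2 | 4-benzyloxy-3,5-dimethoxybenzaldehyde | COc1cc(C=O)cc(OC)c1OCc1ccccc1 | intermediate
3 | 4-benzyloxy-3,5-dimethoxyphenyl formate | COc1cc(OC=O)cc(OC)c1OCc1ccccc1 | intermediate (not isolated)
4 | 4-benzyloxy-3,5-dimethoxyphenol | COc1cc(O)cc(OC)c1OCc1ccccc1 | intermediate
5 | 4-benzyloxy-3,5-dimethoxyphenyl trifluoromethanesulfonate | COc1cc(OS(=O)(=O)C(F)(F)F)cc(OC)c1OCc1ccccc1 | intermediate
6 | 2,3-dihydrofuran | C1CC=CO1 | starting material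
7 | (S)-2-(4-benzyloxy-3,5-dimethoxyphenyl)-2,5-dihydrofuran | COc1cc(cc(OC)c1OCc1ccccc1)[C@@H]1C=CCO1 | intermediate
8 | 4-benzyloxy-3,5-dimethoxyphenylacetylene | C#Cc1cc(OC)c(OCc2ccccc2)c(OC)c1 | intermediate
9 | 1-chloro-2-(4-benzyloxy-3,5-dimethoxyphenyl)acetylene | ClC#Cc1cc(OC)c(OCc2ccccc2)c(OC)c1 | intermediate
10 | (1S,2S,5S)-7-chloro-2,6-bis(4-benzyloxy-3,5-dimethoxyphenyl)-3-oxabicyclo[3.2.0]hept-6-ene | COc1cc(cc(OC)c1OCc1ccccc1)C1=C(Cl)[C@@H]2[C@@H](c3cc(OC)c(OCc4ccccc4)c(OC)c3)OC[C@H]12 | intermediate
11 | (1S,2S,5S)-2,6-bis(4-benzyloxy-3,5-dimethoxyphenyl)-3-oxabicyclo[3.2.0]hept-6-ene | COc1cc(cc(OC)c1OCc1ccccc1)C1=C[C@@H]2[C@@H](c3cc(OC)c(OCc4ccccc4)c(OC)c3)OC[C@H]12 | intermediate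
12 | (1R,2S,5R,6S,7S)-2,6-bis(4-benzyloxy-3,5-dimethoxyphenyl)-3-oxabicyclo[3.2.0]heptane-6,7-diol | COc1cc(cc(OC)c1OCc1ccccc1)[C@]1(O)[C@@H](O)[C@@H]2[C@@H](c3cc(OC)c(OCc4ccccc4)c(OC)c3)OC[C@H]12 | intermediate
13 | (2S,3S,4R)-4-(4-benzyloxy-3,5-dimethoxybenzoyl)-2-(4-benzyloxy-3,5-dimethoxyphenyl)oxolane-3-carbaldehyde | COc1cc(C(=O)[C@H]2CO[C@H](c3cc(OC)c(OCc4ccccc4)c(OC)c3)[C@H]2C=O)cc(OC)c1OCc1ccccc1 | intermediate (not isolated)
14 | [(2S,3R,4R)-2-(4-benzyloxy-3,5-dimethoxyphenyl)-3-(hydroxymethyl)oxolan-4-yl](4-benzyloxy-3,5-dimethoxyphenyl)methanone | COc1cc(C(=O)[C@H]2CO[C@H](c3cc(OC)c(OCc4ccccc4)c(OC)c3)[C@H]2CO)cc(OC)c1OCc1ccccc1 | intermediate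
15 | ciwujiatone, [(2S,3R,4R)-2-(4-hydroxy-3,5-dimethoxyphenyl)-3-(hydroxymethyl)oxolan-4-yl](4-hydroxy-3,5-dimethoxyphenyl)methanone | COc1cc(C(=O)[C@H]2CO[C@H](c3cc(OC)c(O)c(OC)c3)[C@H]2CO)cc(OC)c1O | target

**Step count**

Total: 11 steps. Longest linear sequence: 9 steps (steps 1, 2, 3, 4, 7, 8, 9, 10, 11 from syringaldehyde).

**Steps most likely to fail**

Step 7 (proposed new method). Several processes could defeat it:
- The inductively deactivated alkene may attack too slowly, so that the chloroalkyne is lost to self-coupling or to 1,2-chloroalkynylation.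
- The regiochemical bias between C3 and C4 may be too small.
- The benzylic allylic C2–O bond may ionise, or hydride may shift from C2 into the cationic intermediate.

The fallback uses known reactions only, sets out from 7 and comes back to the route at 11. Dichloroketene (from trichloroacetyl chloride and Zn–Cu couple, Et2O/DME) adds suprafacially to C3=C4 anti to the aryl group. This should give the cis-fused 7,7-dichloro-2-aryl-3-oxabicyclo[3.2.0]heptan-6-one F1, with the ketene carbonyl carbon on the less hindered C4; a regioisomer would be removed here. Zn in AcOH removes both chlorines to give the cyclobutanone F2. Separately, 5-bromo-2-benzyloxy-1,3-dimethoxybenzene F3 is made by benzylating commercial 4-bromo-2,6-dimethoxyphenol and is exchanged with n-BuLi at −78 °C to the aryllithium F4. In the presence of CeCl3, F4 adds to F2 from the convex face to give the tertiary cyclobutanol F5. Dehydration with the Burgess reagent, away from the bridgehead, gives 11, and step 9 follows.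

Step 8. Oxidative addition into the hindered tetrasubstituted alkenyl C–Cl bond may be slow, or a palladium hydride may move the double bond. The fallback uses the chlorine as a latent carbonyl, sets out from 10 and comes back at 13. OsO4/NMO dihydroxylation of the chloroalkene gives, after loss of HCl from the chlorohydrin, the α-hydroxy cyclobutanone F6. NaBH4 reduces it to the diol F7, expected to be the trans diol (C7 epimer of 12) from convex-face hydride delivery. Pb(OAc)4, which cleaves trans as well as cis 1,2-diols, gives keto aldehyde 13, which is reduced as in step 10 to 14.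

Step 10. The cis keto aldehyde may epimerise at C3 or C4 while the slow selective reduction runs, or the ketone may be partly reduced. The fallback gives up selectivity in the reduction and restores the ketone by selective oxidation; it sets out from 12 and comes back at 14. After periodate cleavage, crude 13 is reduced at once and completely with NaBH4 in MeOH at −40 °C to the 1,4-diol F8, a mixture of carbinol epimers. Its benzylic alcohol alone is then re-oxidised with MnO2 in CH2Cl2 under neutral conditions to give 14.

Further compounds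
F1 | step 7 | 7,7-dichloro-2-(4-benzyloxy-3,5-dimethoxyphenyl)-3-oxabicyclo[3.2.0]heptan-6-one (2S, cis-fused, cyclobutanone anti to the aryl) | O=C1C(Cl)(Cl)[C@@H]2[C@@H](c3cc(OC)c(OCc4ccccc4)c(OC)c3)OC[C@H]12
F2 | step 7 | 2-(4-benzyloxy-3,5-dimethoxyphenyl)-3-oxabicyclo[3.2.0]heptan-6-one (2S, cis-fused, cyclobutanone anti to the aryl) | O=C1C[C@@H]2[C@@H](c3cc(OC)c(OCc4ccccc4)c(OC)c3)OC[C@H]12
F3 | step 7 | 5-bromo-2-benzyloxy-1,3-dimethoxybenzene | COc1cc(Br)cc(OC)c1OCc1ccccc1
F4 | step 7 | (4-benzyloxy-3,5-dimethoxyphenyl)lithium | [Li]c1cc(OC)c(OCc2ccccc2)c(OC)c1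
F5 | step 7 | 2,6-bis(4-benzyloxy-3,5-dimethoxyphenyl)-3-oxabicyclo[3.2.0]heptan-6-ol (C6 aryl on the convex face) | COc1cc(cc(OC)c1OCc1ccccc1)[C@@]1(O)C[C@@H]2[C@@H](c3cc(OC)c(OCc4ccccc4)c(OC)c3)OC[C@H]12
F6 | step 8 | 6-hydroxy-2,6-bis(4-benzyloxy-3,5-dimethoxyphenyl)-3-oxabicyclo[3.2.0]heptan-7-one (hydroxyl on the convex face) | COc1cc(cc(OC)c1OCc1ccccc1)[C@]1(O)C(=O)[C@@H]2[C@@H](c3cc(OC)c(OCc4ccccc4)c(OC)c3)OC[C@H]12
F7 | step 8 | 2,6-bis(4-benzyloxy-3,5-dimethoxyphenyl)-3-oxabicyclo[3.2.0]heptane-6,7-diol, C7 epimer of 12 (trans diol) | COc1cc(cc(OC)c1OCc1ccccc1)[C@]1(O)[C@H](O)[C@@H]2[C@@H](c3cc(OC)c(OCc4ccccc4)c(OC)c3)OC[C@H]12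
F8 | step 10 | (4-benzyloxy-3,5-dimethoxyphenyl)[(2S,3R,4R)-2-(4-benzyloxy-3,5-dimethoxyphenyl)-3-(hydroxymethyl)oxolan-4-yl]methanol, mixture of carbinol epimers | COc1cc(C(O)[C@H]2CO[C@H](c3cc(OC)c(OCc4ccccc4)c(OC)c3)[C@H]2CO)cc(OC)c1OCc1ccccc1
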